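**Retrosynthetic overview** (disconnections listed from the first bond made to the last)
1. Ring A (the carbocycle) is bought as an arene: phloroglucinol 1 is C-acylated with isovaleryl chloride 2 to the acylphloroglucinol 3.
2. One C–prenyl bond comes from prenyl bromide 4 (→ 5). The para-hydroxyl is then blocked as a silyl ether (→ 6), so that only the ketone-chelated ortho-oxygen can reach the side chain.
3. Ring B (dihydrofuran, formed second, key step): the single olefin of 6 is epoxidised enantioselectively to the (S)-epoxide 7. The ortho-phenoxide opens it 5-exo with inversion to (2R)-8, as in the biogenesis of hydroxyisopropyl-dihydrofurans.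
4. Last disconnection: the two C–prenyl bonds at the quaternary carbon. Desilylation (9) and double C-prenylation via 10 dearomatise ring A to the enolised trione 11, the target.

Assumption: the stereocentre in the given SMILES is C2 of the dihydrofuran and is read as R; the enol drawn is taken as one tautomer of a freely equilibrating enolised trione.

**Step 1**
Reactants: 1 phloroglucinol (benzene-1,3,5-triol); 2 isovaleryl chloride (3-methylbutanoyl chloride)
Product: 3 phlorisovalerophenone (3-methyl-1-(2,4,6-trihydroxyphenyl)butan-1-one)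
Conditions: AlCl3 (3.5 equiv), PhNO2, 0 → 60 °C, 4 h; then ice/2 M HCl
Reagents that add atoms: none
Why: Friedel–Crafts acylation of the very electron-rich arene stops after one acyl group because the aryl ketone product is deactivated and tied up as its aluminium chelate.

**Step 2**
Reactants: 3 phlorisovalerophenone; 4 prenyl bromide (1-bromo-3-methylbut-2-ene, 1.0 equiv)
Product: 6 1-[2,6-dihydroxy-3-(3-methylbut-2-en-1-yl)-4-(triisopropylsilyloxy)phenyl]-3-methylbutan-1-one, via 3-prenylphlorisovalerophenone 5 (not isolated)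
Conditions: DBU (1.0 equiv), THF, 0 → 23 °C, 16 h; then DBU (1.2 equiv), iPr3SiCl (1.2 equiv), 0 °C, 1 h
Reagents that add atoms: triisopropylsilyl chloride, CC(C)[Si](Cl)(C(C)C)C(C)C
Why: Base-mediated C-alkylation of the ambident acylphloroglucinol anion (phenolate C-prenylation, the reaction used for hop deoxy-acids) gives 5, whose most acidic and only non-chelated hydroxyl, the one para to the ketone, is then silylated selectively, so that the silyl ethers of unreacted 3 and of diprenylated material are removed by chromatography at this stage.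

**Step 3** (key step)
Reactants: 6 1-[2,6-dihydroxy-3-(3-methylbut-2-en-1-yl)-4-(triisopropylsilyloxy)phenyl]-3-methylbutan-1-one
Product: 8 1-[(2R)-6-hydroxy-2-(2-hydroxypropan-2-yl)-4-(triisopropylsilyloxy)-2,3-dihydro-1-benzofuran-7-yl]-3-methylbutan-1-one, via (S)-epoxide 7 (not isolated)
Conditions: ent-Shi ketone (1,2:4,5-di-O-isopropylidene-β-L-erythro-2,3-hexodiulo-2,6-pyranose, 30 mol %), Oxone (2KHSO5·KHSO4·K2SO4, 1.4 equiv), K2CO3 (5.8 equiv), Bu4NHSO4 (5 mol %), aq Na2B4O7 buffer (pH 10.5), MeCN–CH2(OMe)2 1:2, 0 °C, 2 h; then 23 °C, 2 h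
Reagents that add atoms: potassium peroxymonosulfate (the oxidant in Oxone), [K+].[O-]S(=O)(=O)OO
Why: Shi asymmetric epoxidation by the dioxirane of the L-fructose-derived ketone gives the (S)-epoxide 7 (the D-fructose ketone gives R with prenylarenes), and the ketone-chelated ortho-phenoxide, the only oxygen that can reach the epoxide now that the para-oxygen is silylated, opens it by a biomimetic 5-exo-tet SN2 attack at the secondary carbon with inversion, which sets C2 as R.

**Step 4**
Reactants: 8 1-[(2R)-6-hydroxy-2-(2-hydroxypropan-2-yl)-4-(triisopropylsilyloxy)-2,3-dihydro-1-benzofuran-7-yl]-3-methylbutan-1-one; 4 prenyl bromide (two equivalents are incorporated)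
Product: 11 (2R)-6-hydroxy-2-(2-hydroxypropan-2-yl)-7-(3-methylbutanoyl)-5,5-bis(3-methylbut-2-en-1-yl)-2,3-dihydro-1-benzofuran-4(5H)-one (target CNP0104249.1), via desilylated triol 9 (not isolated), via 5-prenyl triol 10 (not isolated)
Conditions: KOH (6 equiv), THF–H2O 1:1, 23 °C, 2 h; then 4 (2.3 equiv), 0 → 23 °C, 6 h; then aq citric acid to pH 4
Reagents that add atoms: none
Why: Hydroxide cleaves the activated aryl silyl ether, and the resulting phloroglucinol polyanion undergoes two successive C-alkylations at the one ring carbon that lies between two oxido groups, the second being the dearomatising alkylation known from the lupulone synthesis, which builds the achiral quaternary carbon without touching the ether stereocentre.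

**Compound list**
1 | phloroglucinol (benzene-1,3,5-triol) | Oc1cc(O)cc(O)c1 | starting material
2 | isovaleryl chloride (3-methylbutanoyl chloride) | CC(C)CC(Cl)=O | starting material
3 | phlorisovalerophenone, 3-methyl-1-(2,4,6-trihydroxyphenyl)butan-1-one | CC(C)CC(=O)c1c(O)cc(O)cc1O | intermediate
4 | prenyl bromide (1-bromo-3-methylbut-2-ene) | CC(C)=CCBr | starting material
5 | 3-methyl-1-[2,4,6-trihydroxy-3-(3-methylbut-2-en-1-yl)phenyl]butan-1-one (not isolated) | CC(C)CC(=O)c1c(O)cc(O)c(CC=C(C)C)c1O | intermediate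
6 | 1-[2,6-dihydroxy-3-(3-methylbut-2-en-1-yl)-4-(triisopropylsilyloxy)phenyl]-3-methylbutan-1-one | CC(C)CC(=O)c1c(O)cc(O[Si](C(C)C)(C(C)C)C(C)C)c(CC=C(C)C)c1O | intermediate
7 | 1-[3-{[(2S)-3,3-dimethyloxiran-2-yl]methyl}-2,6-dihydroxy-4-(triisopropylsilyloxy)phenyl]-3-methylbutan-1-one (not isolated) | CC(C)CC(=O)c1c(O)cc(O[Si](C(C)C)(C(C)C)C(C)C)c(C[C@@H]2OC2(C)C)c1O | intermediate
8 | 1-[(2R)-6-hydroxy-2-(2-hydroxypropan-2-yl)-4-(triisopropylsilyloxy)-2,3-dihydro-1-benzofuran-7-yl]-3-methylbutan-1-one | CC(C)CC(=O)c1c(O)cc(O[Si](C(C)C)(C(C)C)C(C)C)c2c1O[C@@H](C(C)(C)O)C2 | intermediate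
9 | 1-[(2R)-4,6-dihydroxy-2-(2-hydroxypropan-2-yl)-2,3-dihydro-1-benzofuran-7-yl]-3-methylbutan-1-one (not isolated) | CC(C)CC(=O)c1c(O)cc(O)c2c1O[C@@H](C(C)(C)O)C2 | intermediate
10 | 1-[(2R)-4,6-dihydroxy-2-(2-hydroxypropan-2-yl)-5-(3-methylbut-2-en-1-yl)-2,3-dihydro-1-benzofuran-7-yl]-3-methylbutan-1-one (not isolated) | CC(C)CC(=O)c1c(O)c(CC=C(C)C)c(O)c2c1O[C@@H](C(C)(C)O)C2 | intermediate
11 | (2R)-6-hydroxy-2-(2-hydroxypropan-2-yl)-7-(3-methylbutanoyl)-5,5-bis(3-methylbut-2-en-1-yl)-2,3-dihydro-1-benzofuran-4(5H)-one | CC(C)=CCC1(CC=C(C)C)C(=O)C2=C(O[C@@H](C(C)(C)O)C2)C(C(=O)CC(C)C)=C1O | target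

Total step count: 4. Longest linear sequence: 4 steps (1 → 3 → 6 → 8 → 11).

**Steps most likely to fail**

Risk 1 (step 3): the two free ortho-phenols may be oxidised by Oxone or the dioxirane at pH 10.5, and the ee on this crowded prenylarene may be only moderate. The fallback sets out from 6 and comes back at 8, replacing asymmetric catalysis by resolution. Buffered mCPBA (1.1 equiv, NaHCO3, CH2Cl2, 0 °C) epoxidises 6 under non-basic conditions to 7 together with its mirror image, the (R)-epoxide F2. K2CO3 in MeCN at 23 °C then closes both through the same ortho-oxygen, giving 8 and the (2S)-dihydrobenzofuran F3. Preparative chiral SFC (amylose tris(3,5-dimethylphenylcarbamate) phase, CO2/MeOH) removes F3 and delivers 8.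

Risk 2 (step 4): the second, dearomatising prenylation is hindered and may stall at 10 or divert to O-prenyl ethers. Alkylation at the ring-fusion carbon C3a, which is flanked by only one oxido group, is the likely regiochemical leak. The fallback sets out from 8 and comes back at 11, using a smaller, more C-selective electrophile followed by olefin metathesis. After the same KOH desilylation to 9, allyl bromide (2.3 equiv, 0 → 23 °C) gives, through the 5-allyl triol F4, the 5,5-diallyl trione F5, which is isolated. Double cross-metathesis with excess 2-methylbut-2-ene (second-generation Grubbs catalyst, 5 mol %, CH2Cl2, 40 °C) converts both allyl groups into prenyl groups and gives 11.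

Risk 3 (step 2): mono-C-prenylation of 3 is statistical, with diprenylation and O-prenylation as side reactions, and the telescoped silylation may give a mixture that is hard to separate. The fallback sets out from 3 and comes back at 6, reversing the order so that the most nucleophilic oxygen is blocked before alkylation. iPr3SiCl and imidazole in DMF at 0 °C give 1-[2,6-dihydroxy-4-(triisopropylsilyloxy)phenyl]-3-methylbutan-1-one F1. Its sodium phenoxide (NaH, 1.0 equiv, toluene, 0 °C) is then C-prenylated with 4 ortho to the oxido group (contact-ion-pair ortho-alkylation in a non-polar solvent) to give 6.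

**Further compounds**
F1 | step 2 | 1-[2,6-dihydroxy-4-(triisopropylsilyloxy)phenyl]-3-methylbutan-1-one | CC(C)CC(=O)c1c(O)cc(O[Si](C(C)C)(C(C)C)C(C)C)cc1O
F2 | step 3 | 1-[3-{[(2R)-3,3-dimethyloxiran-2-yl]methyl}-2,6-dihydroxy-4-(triisopropylsilyloxy)phenyl]-3-methylbutan-1-one | CC(C)CC(=O)c1c(O)cc(O[Si](C(C)C)(C(C)C)C(C)C)c(C[C@H]2OC2(C)C)c1O
F3 | step 3 | 1-[(2S)-6-hydroxy-2-(2-hydroxypropan-2-yl)-4-(triisopropylsilyloxy)-2,3-dihydro-1-benzofuran-7-yl]-3-methylbutan-1-one | CC(C)CC(=O)c1c(O)cc(O[Si](C(C)C)(C(C)C)C(C)C)c2c1O[C@H](C(C)(C)O)C2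
F4 | step 4 | 1-[(2R)-4,6-dihydroxy-2-(2-hydroxypropan-2-yl)-5-(prop-2-en-1-yl)-2,3-dihydro-1-benzofuran-7-yl]-3-methylbutan-1-one | CC(C)CC(=O)c1c(O)c(CC=C)c(O)c2c1O[C@@H](C(C)(C)O)C2
F5 | step 4 | (2R)-6-hydroxy-2-(2-hydroxypropan-2-yl)-7-(3-methylbutanoyl)-5,5-di(prop-2-en-1-yl)-2,3-dihydro-1-benzofuran-4(5H)-one | C=CCC1(CC=C)C(=O)C2=C(O[C@@H](C(C)(C)O)C2)C(C(=O)CC(C)C)=C1O
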